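Start at the charge. The elm flask, the one asked about, begins as charged substrate, and an earlier run, maple, was made richer and hotter.

| setting | elm | maple | flask |
|---|---|---|---|
| substrate | 0.058 M | 0.087 M | 0.058 M |
| temperature | 90 °C | 96 °C | 90 °C |
| remark | the very flask that is asked about, followed so far | run made earlier |  |
| time |  |  | 20 h |

- elm (time / h: target / %, substrate / %): 2.00: 10, 77; 6.00: 14, 57; 10.0: 16, 40; 15.0: 18, 19
- maple (time / h: target / %, substrate / %): 0.333: 0, 99; 0.667: 3, 90; 1.50: 8, 77; 4.00: 17, 47

(readings scatter by 2 percentage points)

- target, in percent of the substrate first charged, at 20 h
- what to do for the largest gain in target; "none" if nothing gains more than 2 percentage points (south / north-west / east / north-east / none)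
- target present, with what was taken out counted in, in percent of the substrate first charged, after north-west
- target present, with what was taken out counted in, in percent of the substrate first charged, after east

- south: at 20 h raise the temperature by 20 K, then wait 20 h
- north-west: at 20 h take out 90% of the target then present, then wait 20 h
- east: change nothing and wait 20 h more
- north-east: at 20 h add substrate, 50.0% of the amount charged, then wait 20 h

- percent here means substrate units held: one side product counts as two
- what is taken out of target is counted as made
- steps under discussion: substrate <-> intermediate; intermediate <-> target; substrate + target -> side product; target <-> isomer of the product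
- additions bring no volume worth counting

In the first instants, seen in maple, target reads 0% of the charge at 0.333 h and 3% at 0.667 h, while substrate reads 99% and then 90%. These target readings are of the size of the scatter of 2 percentage points, so the lag is a weak reading, but it leaves room for intermediate standing between substrate and target.

In the middle of the elm run, from 6.00 h to 15.0 h, substrate loses 38 points while target gains 4 points. Their ratio is 0.105: the late yield, target gained per part of substrate lost, a differential yield. It is a reading, and a rough one, with a scatter of 2 points on each of the readings behind it.

At 15.0 h the readings leave 63.0% of the charge unread, in other forms. What matters next is how much substrate remains to be spent. Over the last 5.00 h it fell from 40% to 19%, and the same factor again gives an estimate of 9.03% at 20 h.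

The reckoning made here therefore puts target at 19.0% at 20 h. In this reckoning, waiting spends the estimated remainder for 0.95 points, less than the margin, giving 20.0%. Added substrate, if spent, promises 5.3 points. The late yield says nothing about north-west, where target no longer stands as it did in the run.

The forecast gives 21% now, 25% after waiting and 31% after north-west, and chooses north-west: “Removing target spares that loss”. On now and on waiting it stands above the reckoning here.

The flask gives 20.9%, 21.3% after waiting and 32.9% after north-west, and the largest gain, 12 points, makes the choice north-west; the forecast held on each.

    substrate ⇌ intermediate (K = 0.410, k = 0.110 h⁻¹, Ea = 105 kJ mol⁻¹, ΔH = −37.0 kJ mol⁻¹)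
    intermediate ⇌ target (K = 28.0, k = 0.730 h⁻¹, Ea = 102 kJ mol⁻¹, ΔH = 0 kJ mol⁻¹)
    substrate + target → side product (k = 3.60 L mol⁻¹ h⁻¹, Ea = 79.0 kJ mol⁻¹)
    target ⇌ isomer of the product (K = 1.10, k = 0.390 h⁻¹, Ea = 110 kJ mol⁻¹, ΔH = −47.0 kJ mol⁻¹)
    (constants at 90 °C)

At 20.0 h in the elm flask, target goes to isomer of the product 16 times as fast as to side product, counting the forward rate of that reversible step alone. At 4.94 h the same ratio is 3.0. For north-east the late yield gives 5.3 points, and the flask gains 5.1 points. A reading of the same flask at 8.00 h holds 44.5% substrate, so the late yield, counted from the elm reading at 6.00 h, gives 15.3% target, and that flask holds 16.2%.

The readings are simulated from invented constants; scatter was added.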